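**Plan**
- Cuts: C3–C1′ (ring C to ring B) and O1–C2 fall together in the key step. Earlier cuts are C2=C3 (C2 from an amide acetal), O7–prenyl, and the C1′–S bond back to the C1′–H of guaiacol acetate.
- Hardest point: C3 and C1′ are both innately nucleophilic carbons. Three ring oxygens (O7-prenyl, 3′-OH, 4′-OMe) must also end up different, next to an acid- and oxidant-sensitive prenyl ether.
- Enabling feature, ring C: opened at O1–C2, ring C is an o-hydroxyaryl enaminone. Its α-CH (C3) accepts radicals to give an easily oxidised α-amino radical at C2, next to the 2-OH (future O1).
- Enabling feature, ring B: C1′ is the one C–H para to 4′-OMe once O3′ is acylated, so C–H thianthrenation turns it into an aryl-radical source (polarity reversal).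
- Forward: rings A and B are bought. O7 is prenylated, C2 is added and ring B is activated at C1′–H. One photoredox cascade then joins C3–C1′ and closes ring C last, and methanolysis in the same flask frees 3′-OH.
- Stereochemistry: none to set.

Key step: step 4

Remark: the target has no stereocentre, and its only acyclic C=C carries two identical methyl groups. It is therefore achiral, and the request for a single enantiomer needs no action.

**Step 1**
Reactants: 1 2,4-dihydroxyacetophenone; 2 prenyl bromide (1-bromo-3-methylbut-2-ene)
Product: 3 1-[2-hydroxy-4-(3-methylbut-2-enyloxy)phenyl]ethanone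
Conditions: K2CO3 (1.1 equiv), acetone, reflux
Reagents that add atoms: none
Why: Williamson etherification; the 2-OH is locked in a hydrogen bond to the acetyl C=O and is much less acidic and nucleophilic than the 4-OH, so one equivalent of the SN2-active allylic bromide should alkylate O-4 only.

**Step 2**
Reactants: 3 1-[2-hydroxy-4-(3-methylbut-2-enyloxy)phenyl]ethanone; 4 N,N-dimethylformamide dimethyl acetal
Product: 5 (E)-3-(dimethylamino)-1-[2-hydroxy-4-(3-methylbut-2-enyloxy)phenyl]prop-2-en-1-one
Conditions: toluene, 100 °C
Reagents that add atoms: none
Why: Amide-acetal condensation of a methyl ketone (enaminone synthesis); the acetyl CH3 is the only acidic C–H, the chelated phenol resists O-methylation, the temperature lies well below the onset of an aryl prenyl ether Claisen rearrangement, and the E alkene is the thermodynamic isomer.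

**Step 3**
Reactants: 6 2-methoxyphenyl acetate (guaiacol acetate)
Product: 7 5-(3-acetoxy-4-methoxyphenyl)-5H-thianthren-5-ium tetrafluoroborate
Conditions: thianthrene 5-oxide, (CF3CO)2O, HBF4·OEt2, MeCN, 0 °C to rt
Reagents that add atoms: thianthrene 5-oxide, O=S1c2ccccc2Sc2ccccc21; tetrafluoroboric acid (diethyl etherate), [H+].F[B-](F)(F)F
Why: Site-selective arene C–H thianthrenation (electrophilic aromatic substitution by the anhydride-activated sulfoxide); with the phenol oxygen masked as acetate, OMe is the dominant donor, and the bulky, strongly para-selective sulfur electrophile should attack only the C–H para to OMe, which is the future C1′.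

**Step 4**
Reactants: 5 (E)-3-(dimethylamino)-1-[2-hydroxy-4-(3-methylbut-2-enyloxy)phenyl]prop-2-en-1-one; 7 5-(3-acetoxy-4-methoxyphenyl)-5H-thianthren-5-ium tetrafluoroborate
Product: 9 3-(3-hydroxy-4-methoxyphenyl)-7-(3-methylbut-2-enyloxy)-4H-chromen-4-one (target), via 3'-O-acetyl isoflavone 8 (not isolated)
Conditions: fac-Ir(ppy)3 (1 mol %), MeCN, blue LEDs, N2, rt; then K2CO3 (1 equiv), MeOH, rt
Reagents that add atoms: none
Why: Excited fac-Ir(ppy)3 transfers one electron to sulfonium salt 7, whose exocyclic C–S bond breaks to thianthrene and the 3-acetoxy-4-methoxyphenyl σ-radical; this radical adds to the α-CH of enaminone 5 (future C3), and the resulting α-amino radical is oxidised by Ir(IV) to an iminium ion (radical–polar crossover, redox-neutral overall), the acid set free being buffered by the departing dimethylamine. Ring C closes by 6-exo-trig attack of the ring A 2-OH oxygen (O1) on the iminium carbon (C2), and E1cB loss of HNMe2 from the aminal gives the 4-pyranone of 8. The closest known reaction type is the photoredox arylation/chromone annulation of o-hydroxyaryl enaminones with aryl sulfonium and related onium salts, one member of the broad family of radical-triggered enaminone-to-3-substituted-chromone cascades. No stereocentre survives, because the two sp3 centres of the transient aminal (C2, C3) are erased by the elimination. The step needs chemoselectivity for the enaminone C=C over the prenyl C=C and its allylic C–H bonds, and regioselectivity for Cα: the push–pull alkene is only 1,2-disubstituted, has its largest HOMO coefficient at Cα and gives an N-stabilised radical that is drained irreversibly by oxidation, whereas the prenyl alkene is trisubstituted and offers no such sink, and the mild photoreductant should leave aryl ketone, chromone and allyl aryl ether untouched. K2CO3/MeOH then transesterifies the aryl acetate of 8 at room temperature, conditions under which the prenyl ether and the pyranone should persist.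

**Compound list**
1 | 2,4-dihydroxyacetophenone | CC(=O)c1ccc(O)cc1O | starting material
2 | prenyl bromide (1-bromo-3-methylbut-2-ene) | CC(C)=CCBr | starting material
3 | 1-[2-hydroxy-4-(3-methylbut-2-enyloxy)phenyl]ethanone | CC(=O)c1ccc(OCC=C(C)C)cc1O | intermediate
4 | N,N-dimethylformamide dimethyl acetal | COC(OC)N(C)C | starting material
5 | (E)-3-(dimethylamino)-1-[2-hydroxy-4-(3-methylbut-2-enyloxy)phenyl]prop-2-en-1-one | CN(C)/C=C/C(=O)c1ccc(OCC=C(C)C)cc1O | intermediate
6 | 2-methoxyphenyl acetate | COc1ccccc1OC(C)=O | starting material
7 | 5-(3-acetoxy-4-methoxyphenyl)-5H-thianthren-5-ium tetrafluoroborate | COc1ccc(cc1OC(C)=O)[S+]1c2ccccc2Sc2ccccc21.F[B-](F)(F)F | intermediate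
8 | 2-methoxy-5-[7-(3-methylbut-2-enyloxy)-4-oxo-4H-chromen-3-yl]phenyl acetate (3'-O-acetyl isoflavone, not isolated) | COc1ccc(-c2coc3cc(OCC=C(C)C)ccc3c2=O)cc1OC(C)=O | intermediate
9 | 3-(3-hydroxy-4-methoxyphenyl)-7-(3-methylbut-2-enyloxy)-4H-chromen-4-one (7-prenyloxy-3'-hydroxy-4'-methoxyisoflavone) | COc1ccc(-c2coc3cc(OCC=C(C)C)ccc3c2=O)cc1O | target

**Totals**
Total step count: 4. Longest linear sequence: 3 (steps 1, 2, 4). Step 3 is a one-step branch from a commercial arene.

**Steps most likely to fail**

1. **Step 4.**
   - What may go wrong: the aryl radical may be lost before C–C bond formation. It could abstract hydrogen from the allylic and α-oxy C–H bonds of the prenyl ether or from the solvent, or it could add to the prenyl alkene.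
   - Fallback: two-electron cross-coupling that sets out from 5 and comes back at 9. One equivalent of iodine in CHCl3 at rt should attack the enaminone α-carbon and trigger cyclisation with loss of dimethylamine, giving 3-iodo-7-(3-methylbut-2-enyloxy)-4H-chromen-4-one F1.
   - Suzuki–Miyaura coupling of this iodide with commercial (3-hydroxy-4-methoxyphenyl)boronic acid (Pd(dppf)Cl2, Na2CO3, dioxane/water) should then give 9 directly.

2. **Step 3.**
   - What may go wrong: site selectivity may erode through attack para to the acyloxy group. Alternatively, the acetate may be lost in the strongly acidic medium, followed by attack para to the freed OH.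
   - Fallback: mild halogenation and boron chemistry that sets out from 6 (with 5 supplying the partner) and comes back at 8. NBS in MeCN should brominate para to OMe to give 5-bromo-2-methoxyphenyl acetate F2.
   - Miyaura borylation (B2pin2, Pd(dppf)Cl2, KOAc, dioxane) should give 2-methoxy-5-(4,4,5,5-tetramethyl-1,3,2-dioxaborolan-2-yl)phenyl acetate F3.
   - Suzuki–Miyaura coupling of this boronate (K3PO4, dioxane) with 3-iodo-7-(3-methylbut-2-enyloxy)-4H-chromen-4-one F1, made from 5 as described above, should give 8. This re-enters the route at the methanolysis stage of step 4.

3. **Step 1.**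
   - What may go wrong: the ambident phenoxide may be over-alkylated at the chelated 2-OH or C-prenylated on the electron-rich ring.
   - Fallback: it sets out from 1 and comes back at 3 without forming a free phenoxide. A Mitsunobu reaction of 1 with 3-methylbut-2-en-1-ol (PPh3, DIAD, THF, 0 °C) activates the alcohol instead, and only the more acidic, non-chelated 4-OH should serve as the pronucleophile. This fallback makes no new compound.

**Further compounds**
F1 | step 4 | 3-iodo-7-(3-methylbut-2-enyloxy)-4H-chromen-4-one | CC(C)=CCOc1ccc2c(c1)occ(I)c2=O
F2 | step 3 | 5-bromo-2-methoxyphenyl acetate | COc1ccc(Br)cc1OC(C)=O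
F3 | step 3 | 2-methoxy-5-(4,4,5,5-tetramethyl-1,3,2-dioxaborolan-2-yl)phenyl acetate | COc1ccc(cc1OC(C)=O)B1OC(C)(C)C(C)(C)O1
F0 | step 1 | none | none
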